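**Plan**
- Cuts: first the ether bond between the C5 oxygen and the allylic CH2. Then, in one stroke, both C–C bonds that hold the lactone on the benzene ring, C3–C3a and C1–C7a (isobenzofuranone numbering). This leaves a C3a≡C7a aryne, an isocyanide carbon (C1, acid level) and formaldehyde (C3 and O2).
- Enabling feature: the oxygen on C4 of the benzene ring sits directly beside ring-fusion atom C3a. As an alkoxy group flanking the aryne it polarises C3a≡C7a, so a carbon nucleophile enters at C7a and the aryl anion appears at C3a. This is exactly the C=O/CH2 orientation of the γ-lactone ring.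
- Forward, arene: the benzene ring is bought intact (1). The C4/C5 oxygens are tied into a diphenyl ketal (temporary ring) and CHO is exchanged for O. Carbamate-directed silylation and triflation give the aryne precursor, and the three-component annulation closes the furanone ring. Aqueous acid then removes the t-BuN= and ketal helpers.
- Forward, chain: (2E,6E)-farnesyl acetate is hydrated at its terminal alkene (bromohydrin, epoxide, hydride), made into the allylic bromide, and joined last to the more acidic C5–OH.
- Stereochemistry: the target has no stereocentre. Both E alkenes come from 17 and are never touched.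

Key step: step 6

Assumption: the target is achiral, so no enantiomer question arises. Compounds 18 and 19 are racemic at C10 of the chain, and this centre is erased in step 10.

**Step 1**
Reactants: 1 2,3-dihydroxy-4-methoxybenzaldehyde
Product: 2 7-methoxy-2,2-diphenyl-1,3-benzodioxole-4-carbaldehyde
Conditions: Ph2CCl2 (1.3 equiv), Ph2O, 170 °C
Reagents that add atoms: dichlorodiphenylmethane ClC(Cl)(c1ccccc1)c1ccccc1
Why: Catechol ketalisation with a gem-dichloride (double O-alkylation through the stabilised diarylchloromethyl cation) works even on carbonyl-deactivated catechols and ties the future C4/C5 oxygens into one aprotic ring that is stable to base and fluoride.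

**Step 2**
Reactants: 2 7-methoxy-2,2-diphenyl-1,3-benzodioxole-4-carbaldehyde
Product: 4 7-methoxy-2,2-diphenyl-1,3-benzodioxol-4-ol, via aryl formate 3 (not isolated)
Conditions: mCPBA, CH2Cl2, 0 °C → rt; then K2CO3 (cat.), MeOH, rt
Reagents that add atoms: mCPBA OOC(=O)c1cccc(Cl)c1
Why: Baeyer–Villiger oxidation of an electron-rich benzaldehyde proceeds with aryl migration, and transesterification of the formate then exposes the phenol oxygen that will become the leaving group at C3a.

**Step 3**
Reactants: 4 7-methoxy-2,2-diphenyl-1,3-benzodioxol-4-ol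
Product: 5 7-methoxy-2,2-diphenyl-1,3-benzodioxol-4-yl N-isopropylcarbamate
Conditions: i-PrNCO, Et3N (cat.), CH2Cl2, rt
Reagents that add atoms: isopropyl isocyanate CC(C)N=C=O
Why: Base-catalysed addition of a phenol to an isocyanate gives a secondary carbamate that is a strong ortho director and can later be removed under mild E1cB conditions.

**Step 4**
Reactants: 5 7-methoxy-2,2-diphenyl-1,3-benzodioxol-4-yl N-isopropylcarbamate
Product: 8 7-methoxy-2,2-diphenyl-5-(trimethylsilyl)-1,3-benzodioxol-4-yl N-isopropylcarbamate, via N-TBS carbamate 6 (not isolated), via C5-silylated N-TBS carbamate 7 (not isolated)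
Conditions: TBSOTf, TMEDA, Et2O, 0 °C → rt; n-BuLi, TMEDA, −78 °C; TMSCl, −78 °C → rt; aq NaHSO4
Reagents that add atoms: chlorotrimethylsilane C[Si](C)(C)Cl
Why: In this directed ortho-metalation the N-silylated carbamate made in the flask is the strongest director on the ring and has only one free ortho position (C5 of the benzodioxole), so lithiation and silyl quench should occur there and not beside the methoxy group, and the N–Si bond is hydrolysed on work-up.

**Step 5**
Reactants: 8 7-methoxy-2,2-diphenyl-5-(trimethylsilyl)-1,3-benzodioxol-4-yl N-isopropylcarbamate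
Product: 10 7-methoxy-2,2-diphenyl-5-(trimethylsilyl)-1,3-benzodioxol-4-yl trifluoromethanesulfonate, via ortho-silyl phenol 9 (not isolated)
Conditions: DBU, Et2NH, MeCN, 40 °C; then PhNTf2, rt
Reagents that add atoms: N-phenylbis(trifluoromethanesulfonimide) FC(F)(F)S(=O)(=O)N(c1ccccc1)S(=O)(=O)C(F)(F)F
Why: E1cB cleavage of the N–H carbamate, with the isocyanate trapped by Et2NH, frees the phenoxide, which is O-sulfonylated in the same flask to the ortho-silylaryl triflate without touching the C–Si bond or the ketal.

**Step 6**
Reactants: 10 7-methoxy-2,2-diphenyl-5-(trimethylsilyl)-1,3-benzodioxol-4-yl trifluoromethanesulfonate; 11 tert-butyl isocyanide; 12 formaldehyde (cold THF solution of the monomer, freshly made by cracking paraformaldehyde)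
Product: 14 (Z)-1-(tert-butylimino)-6-methoxy-4,5-(diphenylmethylenedioxy)-1,3-dihydroisobenzofuran, via aryne 13 (not isolated)
Conditions: KF, 18-crown-6, THF, 0 °C → rt; 11 (2 equiv) and 12 (3–5 equiv) in excess, 10 added slowly
Reagents that add atoms: none
Why: Fluoride removes the silyl group at C7a and triflate leaves from C3a, giving aryne 13; the isocyanide carbon, an acyl-anion equivalent, adds to C7a, the aryl anion thus formed at C3a adds to formaldehyde, and the alkoxide closes on the nitrilium carbon, so that C1–C7a, C3–C3a and O2–C1 arise in one operation. The closest known reaction type is the three-component coupling of arynes, isocyanides and aldehydes to 1-imino-1,3-dihydroisobenzofurans, which 3-alkoxyarynes undergo in this same orientation. The only ring closed, the five-membered oxygen ring, closes in the 5-exo-dig mode (alkoxide onto the sp nitrilium carbon). No stereocentre is formed; only the C=N geometry arises, expected Z with tert-butyl turned away from C7–H, and it is erased in step 7. Regioselectivity is needed and is secured by the ketal oxygen on C4, whose inductive pull and ring-fusion strain widen the angle at C7a (site of attack) and stabilise negative charge at C3a. Chemoselectivity is also needed: the aprotic ketal leaves no O–H to quench the aryl anion, the isocyanide is the only good carbon nucleophile present, and formaldehyde is the smallest and most electrophilic trap for the doubly ortho-flanked anion.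

**Step 7**
Reactants: 14 (Z)-1-(tert-butylimino)-6-methoxy-4,5-(diphenylmethylenedioxy)-1,3-dihydroisobenzofuran
Product: 16 4,5-dihydroxy-6-methoxyisobenzofuran-1(3H)-one, via ketal-protected phthalide 15 (not isolated)
Conditions: AcOH–H2O (4:1), 100 °C, Ar
Reagents that add atoms: water O
Why: Acid hydrolysis of a cyclic imidate collapses to lactone plus amine (any ring-opened hydroxy amide relactonises under the same conditions), and the same hot aqueous acid hydrolyses the diphenyl ketal, so both helpers leave in one operation.

**Step 8**
Reactants: 17 (2E,6E)-farnesyl acetate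
Product: 18 (2E,6E)-10-bromo-11-hydroxy-3,7,11-trimethyldodeca-2,6-dien-1-yl acetate (racemic at C10)
Conditions: NBS (1.1 equiv), THF–H2O, 0 °C
Reagents that add atoms: N-bromosuccinimide O=C1CCC(=O)N1Br; water O
Why: Bromohydrin formation in a water-rich medium should select the exposed terminal alkene, because the 2,3-alkene is deactivated by the allylic acetate and the internal one is shielded by chain coiling; Markovnikov attack of water sets the tertiary alcohol, and the C10 centre is racemic and is removed later.

**Step 9**
Reactants: 18 (2E,6E)-10-bromo-11-hydroxy-3,7,11-trimethyldodeca-2,6-dien-1-yl acetate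
Product: 19 (2E,6E)-10,11-epoxy-3,7,11-trimethyldodeca-2,6-dien-1-ol (racemic)
Conditions: K2CO3, MeOH, rt
Reagents that add atoms: none
Why: Intramolecular Williamson closure of the bromohydrin to the epoxide and transesterification of the acetate occur under the same mild base.

**Step 10**
Reactants: 19 (2E,6E)-10,11-epoxy-3,7,11-trimethyldodeca-2,6-dien-1-ol
Product: 20 (2E,6E)-3,7,11-trimethyldodeca-2,6-diene-1,11-diol
Conditions: LiAlH4, THF, 0 °C → rt
Reagents that add atoms: none
Why: SN2 hydride opening of a trisubstituted epoxide takes place at the less substituted C10, leaving the tertiary C11 alcohol and erasing the only stereocentre, while isolated trisubstituted alkenes are inert.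

**Step 11**
Reactants: 20 (2E,6E)-3,7,11-trimethyldodeca-2,6-diene-1,11-diol
Product: 21 (6E,10E)-12-bromo-2,6,10-trimethyldodeca-6,10-dien-2-ol
Conditions: CBr4 (1.1 equiv), PPh3 (1.1 equiv), CH2Cl2, −20 → 0 °C; used crude after removal of Ph3PO with pentane
Reagents that add atoms: carbon tetrabromide BrC(Br)(Br)Br
Why: The Appel reaction activates the unhindered primary allylic alcohol much faster than the tertiary one, and SN2 displacement keeps the E geometry.

**Step 12**
Reactants: 16 4,5-dihydroxy-6-methoxyisobenzofuran-1(3H)-one; 21 (6E,10E)-12-bromo-2,6,10-trimethyldodeca-6,10-dien-2-ol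
Product: 22 Farnesylemefuranone E
Conditions: KHCO3 (1.1 equiv), 21 (1.0 equiv), DMF, rt → 40 °C, Ar
Reagents that add atoms: none
Why: In this Williamson ether synthesis the weak base should form only the monoanion of the C5–OH, which is para to the lactone carbonyl, more acidic, and hydrogen-bonded by C4–OH, and SN2 at the primary allylic carbon leaves both E alkenes and the tertiary alcohol untouched.

**Compound list**
1 | 2,3-dihydroxy-4-methoxybenzaldehyde | COc1ccc(C=O)c(O)c1O | starting material
2 | 7-methoxy-2,2-diphenyl-1,3-benzodioxole-4-carbaldehyde | COc1ccc(C=O)c2OC(c3ccccc3)(c3ccccc3)Oc12 | intermediate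
3 | 7-methoxy-2,2-diphenyl-1,3-benzodioxol-4-yl formate | COc1ccc(OC=O)c2OC(c3ccccc3)(c3ccccc3)Oc12 | intermediate
4 | 7-methoxy-2,2-diphenyl-1,3-benzodioxol-4-ol | COc1ccc(O)c2OC(c3ccccc3)(c3ccccc3)Oc12 | intermediate
5 | 7-methoxy-2,2-diphenyl-1,3-benzodioxol-4-yl N-isopropylcarbamate | COc1ccc(OC(=O)NC(C)C)c2OC(c3ccccc3)(c3ccccc3)Oc12 | intermediate
6 | N-(tert-butyldimethylsilyl) derivative of 5 | COc1ccc(OC(=O)N(C(C)C)[Si](C)(C)C(C)(C)C)c2OC(c3ccccc3)(c3ccccc3)Oc12 | intermediate
7 | 5-trimethylsilyl derivative of 6 | COc1cc([Si](C)(C)C)c(OC(=O)N(C(C)C)[Si](C)(C)C(C)(C)C)c2OC(c3ccccc3)(c3ccccc3)Oc12 | intermediate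
8 | 7-methoxy-2,2-diphenyl-5-(trimethylsilyl)-1,3-benzodioxol-4-yl N-isopropylcarbamate | COc1cc([Si](C)(C)C)c(OC(=O)NC(C)C)c2OC(c3ccccc3)(c3ccccc3)Oc12 | intermediate
9 | 7-methoxy-2,2-diphenyl-5-(trimethylsilyl)-1,3-benzodioxol-4-ol | COc1cc([Si](C)(C)C)c(O)c2OC(c3ccccc3)(c3ccccc3)Oc12 | intermediate
10 | 7-methoxy-2,2-diphenyl-5-(trimethylsilyl)-1,3-benzodioxol-4-yl trifluoromethanesulfonate | COc1cc([Si](C)(C)C)c(OS(=O)(=O)C(F)(F)F)c2OC(c3ccccc3)(c3ccccc3)Oc12 | intermediate
11 | tert-butyl isocyanide | CC(C)(C)[N+]#[C-] | starting material
12 | formaldehyde (monomer from paraformaldehyde) | C=O | starting material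
13 | 4,5-didehydro-7-methoxy-2,2-diphenyl-1,3-benzodioxole (aryne) | COC1=CC#CC2=C1OC(c1ccccc1)(c1ccccc1)O2 | intermediate
14 | (Z)-1-(tert-butylimino)-6-methoxy-4,5-(diphenylmethylenedioxy)-1,3-dihydroisobenzofuran | COc1cc2c(CO/C2=N\C(C)(C)C)c2OC(c3ccccc3)(c3ccccc3)Oc12 | intermediate
15 | 6-methoxy-4,5-(diphenylmethylenedioxy)isobenzofuran-1(3H)-one | COc1cc2c(COC2=O)c2OC(c3ccccc3)(c3ccccc3)Oc12 | intermediate
16 | 4,5-dihydroxy-6-methoxyisobenzofuran-1(3H)-one | COc1cc2c(c(O)c1O)COC2=O | intermediate
17 | (2E,6E)-farnesyl acetate | CC(=O)OC/C=C(\C)CC/C=C(\C)CCC=C(C)C | starting material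
18 | (2E,6E)-10-bromo-11-hydroxy-3,7,11-trimethyldodeca-2,6-dien-1-yl acetate, racemic | CC(=O)OC/C=C(\C)CC/C=C(\C)CCC(Br)C(C)(C)O | intermediate
19 | (2E,6E)-10,11-epoxy-3,7,11-trimethyldodeca-2,6-dien-1-ol, racemic | OC/C=C(\C)CC/C=C(\C)CCC1OC1(C)C | intermediate
20 | (2E,6E)-3,7,11-trimethyldodeca-2,6-diene-1,11-diol | OC/C=C(\C)CC/C=C(\C)CCCC(C)(C)O | intermediate
21 | (6E,10E)-12-bromo-2,6,10-trimethyldodeca-6,10-dien-2-ol | BrC/C=C(\C)CC/C=C(\C)CCCC(C)(C)O | intermediate
22 | Farnesylemefuranone E | COc1cc2c(c(O)c1OC/C=C(\C)CC/C=C(\C)CCCC(C)(C)O)COC2=O | target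

**Step count**
Total step count: 12. Longest linear sequence: 8 (steps 1–7 and 12). The chain branch (steps 8–11) runs in parallel.

**Steps most likely to fail**

Step 6. Formaldehyde may polymerise under fluoride faster than it is captured. The doubly flanked aryl anion may then be protonated, or may add to a second aryne, before the C3–C3a bond forms.
- The fallback sets out from 10 and makes the two bonds one after the other by palladium chemistry.
- Ipso-iododesilylation (ICl, CH2Cl2, 0 °C) should give the iodo triflate F1.
- Chemoselective methoxycarbonylation of the C–I bond (Pd(PPh3)4, CO 1 atm, MeOH, Et3N, DMF, 60 °C) should give the ester triflate F2.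
- Stille hydroxymethylation of the triflate (Bu3SnCH2OH, Pd(PPh3)4, LiCl, dioxane, 100 °C) should give the hydroxymethyl ester F3.
- F3 lactonises in the flask to 15. The route is rejoined at 15, which is then treated as in step 7.

Step 12. Both phenols may be alkylated, the C4–OH may compete, or the catecholate may be oxidised by air under basic conditions.
- The fallback sets out from 16 and 20 and leaves out the bromide 21.
- It is a Mitsunobu etherification (PPh3, DIAD, THF, 0 °C → rt) that activates the primary allylic alcohol instead of the phenol.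
- It runs without base and selects the phenol in the proton transfer to the betaine.
- It comes back to the route directly at 22, and no compound outside the list arises (entry F0).

Step 4. Lithiation may occur beside the methoxy group, the N-silyl group may be lost early, or the carbamoyl group may migrate to carbon (anionic ortho-Fries) before the silyl quench.
- The fallback sets out from 4 and replaces metalation by electrophilic halogenation and silyl migration.
- Ortho-bromination (NBS, cat. i-Pr2NH, CH2Cl2, 0 °C) should give the bromophenol F4.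
- HMDS (THF, 70 °C) should give its O-trimethylsilyl ether F5.
- n-BuLi (THF, −78 °C) should trigger Br/Li exchange and a retro-Brook O→C silyl shift to the lithium salt of 9.
- Tf2O converts this salt into 10, where the route is rejoined.

**Further compounds**
F1 | step 6 | 5-iodo-7-methoxy-2,2-diphenyl-1,3-benzodioxol-4-yl trifluoromethanesulfonate | COc1cc(I)c(OS(=O)(=O)C(F)(F)F)c2OC(c3ccccc3)(c3ccccc3)Oc12
F2 | step 6 | methyl 7-methoxy-2,2-diphenyl-4-(trifluoromethylsulfonyloxy)-1,3-benzodioxole-5-carboxylate | COC(=O)c1cc(OC)c2OC(c3ccccc3)(c3ccccc3)Oc2c1OS(=O)(=O)C(F)(F)F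
F3 | step 6 | methyl 4-(hydroxymethyl)-7-methoxy-2,2-diphenyl-1,3-benzodioxole-5-carboxylate | COC(=O)c1cc(OC)c2OC(c3ccccc3)(c3ccccc3)Oc2c1CO
F0 | step 12 | none | none
F4 | step 4 | 5-bromo-7-methoxy-2,2-diphenyl-1,3-benzodioxol-4-ol | COc1cc(Br)c(O)c2OC(c3ccccc3)(c3ccccc3)Oc12
F5 | step 4 | (5-bromo-7-methoxy-2,2-diphenyl-1,3-benzodioxol-4-yloxy)trimethylsilane | COc1cc(Br)c(O[Si](C)(C)C)c2OC(c3ccccc3)(c3ccccc3)Oc12
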